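**Retrosynthetic overview**

1. The ten-membered carbocycle (germacrane locants C1–C10) is formed last, at the C3(sp3)–C4(sp2) bond, by a one-pot double cross-coupling on the 1,1-dibromoalkene 19: Stille hydroxymethylation (C15) at the bromine trans to C6, then intramolecular B-alkyl Suzuki–Miyaura coupling of the C3 pinacolboronate at the bromine cis to C6.
2. Enabling feature: C4 carries two bromines that the lactone carbon C6 on C5 makes different (trans and cis). The seco chain is pre-folded by the trans-fused five-membered lactone ring (O–C6–C7–C11–C12) and the E-olefin C1=C10, so only four ring bonds rotate freely.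
3. The γ-lactone is formed first, by lactonization of O6 onto C12 after an indium Barbier union (C7–C8 bond) of aldehyde 6 with allyl bromide 10. C6 comes from D-glyceraldehyde and controls C7 and C8.
4. Aldehyde 6 comes from cross-metathesis of 4-methyl itaconate with a butenyl pinacolboronate, which sets the E-olefin C1=C10 and brings C3 as its boronate. C4 is added to the C5 aldehyde as CBr2 by Corey–Fuchs olefination.
5. The exo-methylene C11=C13 is masked as its dimethylamine adduct before the palladium step and released in the last step.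

Key step: step 15

Remark: locants are germacrane locants (ring C1–C10, lactone carbons C11–C13 with O on C6, C14 = CHO on C10, C15 = CH2OH on C4); 1, 2, 7 and 8 are taken as commercial; "pinacolboryl" means 4,4,5,5-tetramethyl-1,3,2-dioxaborolan-2-yl; C11 of the amine adducts 17–22 forms as an inconsequential epimer mixture and is left undefined in the SMILES.

**Route**

Step 1
Reactants: 1 4-methyl itaconate; 2 but-3-enyl pinacolboronate
Product: 3 E-alkylidene succinic acid half ester
Conditions: second-generation Hoveyda–Grubbs catalyst (5 mol%), 2 (2 equiv), CH2Cl2, 40 °C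
Reagents that add atoms: none
Why: Olefin cross-metathesis of a terminal alkene with the 1,1-disubstituted acrylic acid unit should give the thermodynamically preferred E-trisubstituted olefin (chain trans to the conjugated carboxyl), which is the C1=C10 geometry of the target, with ethene as the only by-product.

Step 2
Reactants: 3 E-alkylidene succinic acid half ester
Product: 4 allylic alcohol ester
Conditions: BH3·SMe2 (1.2 equiv), THF, −10 to 0 °C; MeOH quench
Reagents that add atoms: none
Why: Borane reduces a free carboxylic acid far faster than a methyl ester or a trisubstituted electron-poor olefin, so the conjugated acid should be taken selectively to the allylic alcohol (chemoselective borane reduction), which is silylated without delay to forestall lactonization onto the ester.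

Step 3
Reactants: 4 allylic alcohol ester
Product: 5 silyl ether ester
Conditions: t-BuPh2SiCl, imidazole, CH2Cl2, 0 °C
Reagents that add atoms: tert-butyl(chloro)diphenylsilane, CC(C)(C)[Si](Cl)(c1ccccc1)c1ccccc1
Why: Routine silylation of the primary allylic alcohol; the tert-butyldiphenylsilyl ether is chosen because it has to survive the aqueous acid of step 9.

Step 4
Reactants: 5 silyl ether ester
Product: 6 β,γ-unsaturated aldehyde
Conditions: i-Bu2AlH (1.1 equiv), CH2Cl2, −78 °C; aqueous potassium sodium tartrate
Reagents that add atoms: none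
Why: Partial reduction of a methyl ester with i-Bu2AlH at −78 °C stops at the aluminium hemiacetal, which should release the β,γ-unsaturated aldehyde on work-up, while the alkyl pinacolboronate and the silyl ether are inert.

Step 5
Reactants: 7 D-glyceraldehyde acetonide; 8 methyl acrylate
Product: 9 Morita–Baylis–Hillman adduct
Conditions: DABCO (0.3 equiv), dioxane/H2O (1:1), rt
Reagents that add atoms: none
Why: Morita–Baylis–Hillman reaction of the reactive α-alkoxy aldehyde with methyl acrylate; the new carbinol centre forms as a mixture, which is irrelevant because it becomes sp2 in step 6, while the dioxolane centre (the future C6) is untouched.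

Step 6
Reactants: 9 Morita–Baylis–Hillman adduct
Product: 10 Z-allyl bromide
Conditions: NBS, Me2S, CH2Cl2, 0 °C to rt
Reagents that add atoms: N-bromosuccinimide, O=C1CCC(=O)N1Br
Why: The bromosulfonium salt from NBS and Me2S activates the allylic hydroxyl and bromide attacks in the SN2′ sense, which should give the more stable Z-configured 2-(bromomethyl)enoate (dioxolane trans to the ester) under neutral conditions that spare the acetonide.

Step 7
Reactants: 6 β,γ-unsaturated aldehyde; 10 Z-allyl bromide
Product: 11 homoallylic alcohol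
Conditions: In powder (1.5 equiv), THF/H2O (3:1), rt
Reagents that add atoms: none
Why: Barbier allylation through a chair-like six-membered transition state: the Z-configured allylindium places the dioxolanyl group axial and the aldehyde chain equatorial, which should give the syn relation between the new C8 hydroxyl and the C7 substituent, and the aldehyde should add to the C7 face anti to the C6–O bond of the conformer in which C6–H eclipses the olefin (allylic 1,3-strain), so that both new stereocentres are set from the glyceraldehyde-derived C6.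

Step 8
Reactants: 11 homoallylic alcohol
Product: 12 isovalerate
Conditions: 3-methylbutanoyl chloride, pyridine, DMAP (cat.), CH2Cl2, −20 to 0 °C
Reagents that add atoms: 3-methylbutanoyl chloride, CC(C)CC(=O)Cl
Why: Pyridine/DMAP-mediated acylation of the secondary C8 alcohol with the acid chloride at low temperature should outpace lactonization onto the acrylate ester and installs the isovalerate of the target while O6 is still blocked in the acetonide.

Step 9
Reactants: 12 isovalerate
Product: 14 lactone alcohol, via diol 13 (not isolated)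
Conditions: AcOH/H2O (4:1), 45 °C; then PPTS (cat.), toluene, 60 °C
Reagents that add atoms: none
Why: Aqueous acid cleaves the terminal acetonide, and the freed secondary C6 hydroxyl should close the five-membered lactone onto the acrylate ester (acid-catalysed transesterification, five-membered ring favoured over the six-membered lactone through the primary C5 hydroxyl), giving the trans-disubstituted α-methylene-γ-butyrolactone without touching C6, C7 or C8.

Step 10
Reactants: 14 lactone alcohol
Product: 15 lactone aldehyde
Conditions: Dess–Martin periodinane, NaHCO3, CH2Cl2, 0 °C to rt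
Reagents that add atoms: none
Why: Dess–Martin oxidation of the primary alcohol under buffered, non-epimerizing conditions should give the α-acyloxy aldehyde, which is used crude.

Step 11
Reactants: 15 lactone aldehyde
Product: 16 dibromoalkene
Conditions: CBr4, PPh3, CH2Cl2, −20 to 0 °C
Reagents that add atoms: carbon tetrabromide, BrC(Br)(Br)Br
Why: The first stage of the Corey–Fuchs reaction (Wittig-type olefination with the dibromomethylene ylide from CBr4 and PPh3) should convert the aldehyde into the 1,1-dibromoalkene under neutral conditions at low temperature, so that the adjacent C6 centre is not epimerized.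

Step 12
Reactants: 16 dibromoalkene
Product: 17 dimethylamine adduct
Conditions: Me2NH (2 M in THF), THF, 0 °C
Reagents that add atoms: dimethylamine, CNC
Why: Aza-Michael addition of dimethylamine to the α-methylene lactone is fast and clean and masks the C11=C13 acceptor, which would otherwise be open to Heck-type insertion by the vinylpalladium species of step 15; the new C11 centre is removed again in step 16.

Step 13
Reactants: 17 dimethylamine adduct
Product: 18 allylic alcohol
Conditions: Bu4NF, AcOH (1:1), THF, 0 °C to rt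
Reagents that add atoms: none
Why: Fluoride cleaves the silyl ether, and buffering with acetic acid should suppress base-induced elimination of HBr from the dibromoalkene and attack on the esters.

Step 14
Reactants: 18 allylic alcohol
Product: 19 dibromoalkene enal
Conditions: activated MnO2, CH2Cl2, rt
Reagents that add atoms: none
Why: MnO2 oxidizes only the allylic primary alcohol and stops at the aldehyde, giving the E-configured enal (C14) of the target without isomerization.

Step 15
Reactants: 19 dibromoalkene enal
Product: 21 macrocyclic amine adduct, via bromoallyl alcohol 20 (not isolated)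
Conditions: Pd2(dba)3 (5 mol%), tri(2-furyl)phosphine (20 mol%), Bu3SnCH2OH (1.05 equiv), toluene, 80 °C; then slow addition into Pd(OAc)2 (10 mol%), RuPhos (20 mol%), K3PO4 (3 equiv), toluene/H2O (10:1), 80 °C, final 1 mM
Reagents that add atoms: tributyl(hydroxymethyl)stannane, CCCC[Sn](CCCC)(CCCC)CO
Why: Zerovalent palladium first inserts into the less hindered C4–Br bond trans to C6, and Stille transfer of the hydroxymethyl group from tin, which needs no base so that the alkyl pinacolboronate stays silent, gives the Z-bromoallylic alcohol 20; after dilution and addition of base the remaining C4–Br bond cis to C6 undergoes oxidative addition, the phosphate-activated C3 boronate transmetalates within the same molecule, and reductive elimination with retention forms the C3–C4 bond. The closest known reactions are the trans-selective mono-coupling of 1,1-dibromoalkenes followed by a second coupling, and the B-alkyl Suzuki–Miyaura macrocyclization. The ten-membered carbocycle is closed by C(sp3)–C(sp2) reductive elimination from an eleven-membered palladacycle, with both olefins endocyclic. No stereocentre is created; the geometry of the C4=C5 olefin (C3 cis to C6, CH2OH trans) follows from the order of the two stereoretentive couplings, which is dictated by the C6-bearing substituent that differentiates the two bromines. The step needs site selectivity between the bromines, tin-before-boron chemoselectivity, and ring closure in preference to oligomerization and to Heck insertion into the lactone olefin; these should be secured by the cis/trans differentiation, by withholding base in the first stage, by high dilution together with the three rigid elements (Z-bromoalkene, trans-lactone ring, E-enal), and by the amine mask on C11=C13.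

Step 16
Reactants: 21 macrocyclic amine adduct
Product: 23 target CNP0345200.3, via ammonium iodide 22 (not isolated)
Conditions: MeI (excess), MeCN, rt; then aqueous NaHCO3, rt
Reagents that add atoms: none
Why: Exhaustive methylation gives the trimethylammonium salt, from which bicarbonate induces E1cB (Hofmann-type) elimination of trimethylamine to restore the C11=C13 exo-methylene; the free allylic alcohol, the enal and the isovalerate do not react with MeI or bicarbonate.

**Compound list**

1 | 4-methyl itaconate (4-methoxy-2-methylidene-4-oxobutanoic acid) | C=C(CC(=O)OC)C(=O)O | starting material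
2 | 2-(but-3-en-1-yl)-4,4,5,5-tetramethyl-1,3,2-dioxaborolane | C=CCCB1OC(C)(C)C(C)(C)O1 | starting material
3 | (2E)-2-(2-methoxy-2-oxoethyl)-6-(pinacolboryl)hex-2-enoic acid | OC(=O)/C(CC(=O)OC)=C/CCB1OC(C)(C)C(C)(C)O1 | intermediate
4 | methyl (3E)-3-(hydroxymethyl)-7-(pinacolboryl)hept-3-enoate | OC/C(CC(=O)OC)=C/CCB1OC(C)(C)C(C)(C)O1 | intermediate
5 | methyl (3E)-3-{[tert-butyl(diphenyl)silyl]oxymethyl}-7-(pinacolboryl)hept-3-enoate | CC(C)(C)[Si](OC/C(CC(=O)OC)=C/CCB1OC(C)(C)C(C)(C)O1)(c1ccccc1)c1ccccc1 | intermediate
6 | (3E)-3-{[tert-butyl(diphenyl)silyl]oxymethyl}-7-(pinacolboryl)hept-3-enal | CC(C)(C)[Si](OC/C(CC=O)=C/CCB1OC(C)(C)C(C)(C)O1)(c1ccccc1)c1ccccc1 | intermediate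
7 | (4R)-2,2-dimethyl-1,3-dioxolane-4-carbaldehyde (D-glyceraldehyde acetonide) | O=C[C@H]1COC(C)(C)O1 | starting material
8 | methyl acrylate | C=CC(=O)OC | starting material
9 | methyl 2-{[(4R)-2,2-dimethyl-1,3-dioxolan-4-yl](hydroxy)methyl}prop-2-enoate, both carbinol epimers | C=C(C(=O)OC)C(O)[C@H]1COC(C)(C)O1 | intermediate
10 | methyl (2Z)-2-(bromomethyl)-3-[(4S)-2,2-dimethyl-1,3-dioxolan-4-yl]prop-2-enoate | COC(=O)/C(CBr)=C/[C@H]1COC(C)(C)O1 | intermediate
11 | methyl (3R,4R,6E)-6-{[tert-butyl(diphenyl)silyl]oxymethyl}-3-[(4S)-2,2-dimethyl-1,3-dioxolan-4-yl]-4-hydroxy-2-methylidene-9-(pinacolboryl)non-6-enoate | C=C(C(=O)OC)[C@@H]([C@H]1COC(C)(C)O1)[C@H](O)C/C(CO[Si](c1ccccc1)(c1ccccc1)C(C)(C)C)=C\CCB1OC(C)(C)C(C)(C)O1 | intermediate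
12 | methyl (3R,4R,6E)-6-{[tert-butyl(diphenyl)silyl]oxymethyl}-3-[(4S)-2,2-dimethyl-1,3-dioxolan-4-yl]-2-methylidene-4-(3-methylbutanoyloxy)-9-(pinacolboryl)non-6-enoate | C=C(C(=O)OC)[C@@H]([C@H]1COC(C)(C)O1)[C@H](OC(=O)CC(C)C)C/C(CO[Si](c1ccccc1)(c1ccccc1)C(C)(C)C)=C\CCB1OC(C)(C)C(C)(C)O1 | intermediate
13 | methyl (3S,4R,6E)-6-{[tert-butyl(diphenyl)silyl]oxymethyl}-3-[(1S)-1,2-dihydroxyethyl]-2-methylidene-4-(3-methylbutanoyloxy)-9-(pinacolboryl)non-6-enoate | C=C(C(=O)OC)[C@@H]([C@H](O)CO)[C@H](OC(=O)CC(C)C)C/C(CO[Si](c1ccccc1)(c1ccccc1)C(C)(C)C)=C\CCB1OC(C)(C)C(C)(C)O1 | intermediate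
14 | (4R,5S)-4-[(1R,3E)-3-{[tert-butyl(diphenyl)silyl]oxymethyl}-1-(3-methylbutanoyloxy)-6-(pinacolboryl)hex-3-en-1-yl]-5-(hydroxymethyl)-3-methylidenedihydrofuran-2(3H)-one | C=C1C(=O)O[C@H](CO)[C@H]1[C@H](OC(=O)CC(C)C)C/C(CO[Si](c2ccccc2)(c2ccccc2)C(C)(C)C)=C\CCB2OC(C)(C)C(C)(C)O2 | intermediate
15 | (2S,3R)-3-[(1R,3E)-3-{[tert-butyl(diphenyl)silyl]oxymethyl}-1-(3-methylbutanoyloxy)-6-(pinacolboryl)hex-3-en-1-yl]-4-methylidene-5-oxotetrahydrofuran-2-carbaldehyde | C=C1C(=O)O[C@H](C=O)[C@H]1[C@H](OC(=O)CC(C)C)C/C(CO[Si](c2ccccc2)(c2ccccc2)C(C)(C)C)=C\CCB2OC(C)(C)C(C)(C)O2 | intermediate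
16 | (4R,5S)-5-(2,2-dibromoethenyl)-3-methylidene-4-[(1R,3E)-3-{[tert-butyl(diphenyl)silyl]oxymethyl}-1-(3-methylbutanoyloxy)-6-(pinacolboryl)hex-3-en-1-yl]dihydrofuran-2(3H)-one | C=C1C(=O)O[C@H](C=C(Br)Br)[C@H]1[C@H](OC(=O)CC(C)C)C/C(CO[Si](c2ccccc2)(c2ccccc2)C(C)(C)C)=C\CCB2OC(C)(C)C(C)(C)O2 | intermediate
17 | (4R,5S)-5-(2,2-dibromoethenyl)-3-[(dimethylamino)methyl]-4-[(1R,3E)-3-{[tert-butyl(diphenyl)silyl]oxymethyl}-1-(3-methylbutanoyloxy)-6-(pinacolboryl)hex-3-en-1-yl]dihydrofuran-2(3H)-one, C3 epimers | CN(C)CC1C(=O)O[C@H](C=C(Br)Br)[C@H]1[C@H](OC(=O)CC(C)C)C/C(CO[Si](c2ccccc2)(c2ccccc2)C(C)(C)C)=C\CCB2OC(C)(C)C(C)(C)O2 | intermediate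
18 | (4R,5S)-5-(2,2-dibromoethenyl)-3-[(dimethylamino)methyl]-4-[(1R,3E)-3-(hydroxymethyl)-1-(3-methylbutanoyloxy)-6-(pinacolboryl)hex-3-en-1-yl]dihydrofuran-2(3H)-one, C3 epimers | CN(C)CC1C(=O)O[C@H](C=C(Br)Br)[C@H]1[C@H](OC(=O)CC(C)C)C/C(CO)=C\CCB2OC(C)(C)C(C)(C)O2 | intermediate
19 | (4R,5S)-5-(2,2-dibromoethenyl)-3-[(dimethylamino)methyl]-4-[(1R,3E)-3-formyl-1-(3-methylbutanoyloxy)-6-(pinacolboryl)hex-3-en-1-yl]dihydrofuran-2(3H)-one, C3 epimers | CN(C)CC1C(=O)O[C@H](C=C(Br)Br)[C@H]1[C@H](OC(=O)CC(C)C)C/C(C=O)=C\CCB2OC(C)(C)C(C)(C)O2 | intermediate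
20 | (4R,5S)-5-[(1Z)-2-bromo-3-hydroxyprop-1-en-1-yl]-3-[(dimethylamino)methyl]-4-[(1R,3E)-3-formyl-1-(3-methylbutanoyloxy)-6-(pinacolboryl)hex-3-en-1-yl]dihydrofuran-2(3H)-one, C3 epimers | CN(C)CC1C(=O)O[C@H](/C=C(/CO)Br)[C@H]1[C@H](OC(=O)CC(C)C)C/C(C=O)=C\CCB2OC(C)(C)C(C)(C)O2 | intermediate
21 | (6R,7R,8R)-13-(dimethylamino)-15-hydroxy-14-oxo-11,13-dihydrogermacra-1(10)E,4E-dien-6,12-olid-8-yl 3-methylbutanoate, C11 epimers | CN(C)CC1C(=O)O[C@@H]2/C=C(/CO)CC/C=C(/C=O)C[C@@H](OC(=O)CC(C)C)[C@@H]12 | intermediate
22 | N,N,N-trimethylammonium iodide of 21 | C[N+](C)(C)CC1C(=O)O[C@@H]2/C=C(/CO)CC/C=C(/C=O)C[C@@H](OC(=O)CC(C)C)[C@@H]12.[I-] | intermediate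
23 | (6R,7R,8R)-15-hydroxy-14-oxogermacra-1(10)E,4E,11(13)-trien-6,12-olid-8-yl 3-methylbutanoate (CNP0345200.3) | C=C1C(=O)O[C@@H]2/C=C(/CO)CC/C=C(/C=O)C[C@@H](OC(=O)CC(C)C)[C@@H]12 | target

**Step count and risks**

Total step count: 16. Longest linear sequence: 14 steps (steps 1–4, then 7–16); steps 5 and 6 prepare the allyl bromide 10.

The three steps most likely to fail:

Step 15 (key step). Oligomerization or protodeboronation may outrun the intramolecular transmetalation of the rather unreactive pinacolboronate, and residual stannane may attack the second bromine. The fallback sets out from 19 and returns at 21. The C3–B bond is oxidized with trimethylamine N-oxide (THF, 60 °C) to the primary alcohol F1, which PPh3, I2 and imidazole convert into the primary iodide F2. Stille hydroxymethylation as in the first stage of step 15 (Pd2(dba)3, tri(2-furyl)phosphine, Bu3SnCH2OH, toluene, 80 °C) gives the Z-bromoallylic alcohol iodide F3. The same C3–C4 bond is then closed by a nickel-catalysed reductive cross-electrophile coupling (NiBr2·MeOCH2CH2OMe, 4,4′-di-tert-butyl-2,2′-bipyridine, Mn powder, NaI, DMA, high dilution), a radical pathway that needs neither base nor an organoboron partner.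

Step 7. Poor facial selectivity at C7 (addition syn instead of anti to the C6–O bond) or erosion of the syn preference would scramble C7 and C8. The fallback sets out from 10 and returns at 11. Copper-catalysed borylation (B2pin2, CuCl cat., K3PO4, THF) converts the bromide into the allyl pinacolboronate F4 of the same olefin geometry. F4 adds to 6 through a closed six-membered transition state under a chiral phosphoric acid catalyst, 3,3′-bis(2,4,6-triisopropylphenyl)-1,1′-binaphthyl-2,2′-diyl hydrogen phosphate of the handedness required for 11, so that the syn relation follows stereospecifically from the olefin geometry and the C7 face is chosen by the catalyst.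

Step 9. Migration of the isovaleryl group from O8 to O6, or competing six-membered lactone formation through the primary C5 hydroxyl, may divert the lactonization. The fallback sets out from 12 and returns at 14. Acetonide cleavage is stopped at the diol 13 (AcOH/H2O, rt), which is isolated. Selective silylation of the primary C5 hydroxyl (Et3SiCl, imidazole, −40 °C) gives the mono-triethylsilyl ether F5, in which only the C6 hydroxyl can lactonize (PPTS, toluene, 60 °C) to the silylated lactone F6. Mild acid (AcOH/THF/H2O) then removes the triethylsilyl group.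

Further compounds
F1 | step 15 | (4R,5S)-5-(2,2-dibromoethenyl)-3-[(dimethylamino)methyl]-4-[(1R,3E)-3-formyl-6-hydroxy-1-(3-methylbutanoyloxy)hex-3-en-1-yl]dihydrofuran-2(3H)-one, C3 epimers | CN(C)CC1C(=O)O[C@H](C=C(Br)Br)[C@H]1[C@H](OC(=O)CC(C)C)C/C(C=O)=C\CCO
F2 | step 15 | (4R,5S)-5-(2,2-dibromoethenyl)-3-[(dimethylamino)methyl]-4-[(1R,3E)-3-formyl-6-iodo-1-(3-methylbutanoyloxy)hex-3-en-1-yl]dihydrofuran-2(3H)-one, C3 epimers | CN(C)CC1C(=O)O[C@H](C=C(Br)Br)[C@H]1[C@H](OC(=O)CC(C)C)C/C(C=O)=C\CCI
F3 | step 15 | (4R,5S)-5-[(1Z)-2-bromo-3-hydroxyprop-1-en-1-yl]-3-[(dimethylamino)methyl]-4-[(1R,3E)-3-formyl-6-iodo-1-(3-methylbutanoyloxy)hex-3-en-1-yl]dihydrofuran-2(3H)-one, C3 epimers | CN(C)CC1C(=O)O[C@H](/C=C(/CO)Br)[C@H]1[C@H](OC(=O)CC(C)C)C/C(C=O)=C\CCI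
F4 | step 7 | methyl (2E)-3-[(4S)-2,2-dimethyl-1,3-dioxolan-4-yl]-2-[(pinacolboryl)methyl]prop-2-enoate | COC(=O)/C(CB1OC(C)(C)C(C)(C)O1)=C/[C@H]1COC(C)(C)O1
F5 | step 9 | methyl (3S,4R,6E)-6-{[tert-butyl(diphenyl)silyl]oxymethyl}-3-[(1S)-1-hydroxy-2-(triethylsilyloxy)ethyl]-2-methylidene-4-(3-methylbutanoyloxy)-9-(pinacolboryl)non-6-enoate | C=C(C(=O)OC)[C@@H]([C@H](O)CO[Si](CC)(CC)CC)[C@H](OC(=O)CC(C)C)C/C(CO[Si](c1ccccc1)(c1ccccc1)C(C)(C)C)=C\CCB1OC(C)(C)C(C)(C)O1
F6 | step 9 | (4R,5S)-4-[(1R,3E)-3-{[tert-butyl(diphenyl)silyl]oxymethyl}-1-(3-methylbutanoyloxy)-6-(pinacolboryl)hex-3-en-1-yl]-3-methylidene-5-[(triethylsilyloxy)methyl]dihydrofuran-2(3H)-one | C=C1C(=O)O[C@H](CO[Si](CC)(CC)CC)[C@H]1[C@H](OC(=O)CC(C)C)C/C(CO[Si](c2ccccc2)(c2ccccc2)C(C)(C)C)=C\CCB2OC(C)(C)C(C)(C)O2
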